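## Retrosynthetic overview
1. Surinamensinol A ⇒ remove the C7‑O silyl group and hydrate an allyl group anti‑Markovnikov. The 3‑hydroxypropyl chain is carried through the route as the allyl group of eugenol.
2. C9 methyl ⇒ CH2OTs ⇒ CH2OH ⇒ N‑acyl oxazolidinone (hydride displacement, then reductive removal of the auxiliary).
3. Key disconnection C7–C8: a boron‑mediated Evans syn glycolate aldol joins an aryloxyacetyl imide to 3,4,5‑trimethoxybenzaldehyde and sets both stereocentres in one step.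
4. Imide ⇒ (S)‑4‑benzyloxazolidin‑2‑one + eugenol + ethyl bromoacetate (Williamson ether, saponification, acid chloride, N‑acylation).
5. No ring is formed. Both benzene rings are bought, and the oxazolidinone ring is a bought auxiliary that is recovered.

Assumption: neolignan numbering is used (C7 = benzylic carbinol carbon, C8 = aryloxy‑bearing carbon, C9 = methyl carbon), and the given SMILES reads as (7R,8R), the threo (syn) isomer.

## Route

Step 1
Reactants: 1 eugenol (4‑allyl‑2‑methoxyphenol); 2 ethyl bromoacetate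
Product: 3 ethyl 2‑(4‑allyl‑2‑methoxyphenoxy)acetate
Conditions: K2CO3 (2 equiv), acetone, reflux, 6 h
Reagents that add atoms: none
Why: Williamson ether synthesis: K2CO3 forms the phenoxide, which displaces the activated primary bromide by SN2, and this weak base does not move the allyl double bond into conjugation.

Step 2
Reactants: 3 ethyl 2‑(4‑allyl‑2‑methoxyphenoxy)acetate
Product: 4 2‑(4‑allyl‑2‑methoxyphenoxy)acetic acid
Conditions: LiOH·H2O (2 equiv), THF/H2O 3:1, rt, 2 h; then 1 M HCl to pH 2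
Reagents that add atoms: lithium hydroxide, [Li+].[OH-]
Why: Ester saponification (acyl substitution) is irreversible once the carboxylate forms, and the aryl ethers and the alkene are inert to aqueous LiOH at room temperature.

Step 3
Reactants: 4 2‑(4‑allyl‑2‑methoxyphenoxy)acetic acid
Product: 5 2‑(4‑allyl‑2‑methoxyphenoxy)acetyl chloride
Conditions: (COCl)2 (1.3 equiv), DMF (2 mol %), CH2Cl2, 0 °C to rt, 2 h; evaporate, use crude
Reagents that add atoms: oxalyl chloride, O=C(Cl)C(=O)Cl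
Why: Acid chloride formation through the catalytic Vilsmeier‑type chloroiminium salt needs no Lewis acid and gives only gases beside the product, so neither the alkene nor the electron‑rich ring reacts.

Step 4
Reactants: 5 2‑(4‑allyl‑2‑methoxyphenoxy)acetyl chloride; 6 (S)‑4‑benzyloxazolidin‑2‑one
Product: 8 (S)‑3‑[2‑(4‑allyl‑2‑methoxyphenoxy)acetyl]‑4‑benzyloxazolidin‑2‑one, via N‑lithio oxazolidinone 7 (not isolated)
Conditions: 6, n‑BuLi (1.0 equiv), THF, −78 °C, 20 min; then 5 in THF, −78 °C to 0 °C, 1 h; sat. aq. NH4Cl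
Reagents that add atoms: n‑butyllithium, [Li]CCCC (its Li stands only in 7)
Why: N‑acylation of the lithiated Evans auxiliary by nucleophilic acyl substitution is fast at −78 °C, which outruns ketene formation from 5, and the auxiliary stereocentre is not touched.

Step 5
Reactants: 8 (S)‑3‑[2‑(4‑allyl‑2‑methoxyphenoxy)acetyl]‑4‑benzyloxazolidin‑2‑one; 9 3,4,5‑trimethoxybenzaldehyde
Product: 12 (S)‑4‑benzyl‑3‑[(2S,3R)‑2‑(4‑allyl‑2‑methoxyphenoxy)‑3‑hydroxy‑3‑(3,4,5‑trimethoxyphenyl)propanoyl]oxazolidin‑2‑one, via Z‑dibutylboron enolate 10 (not isolated), via dibutylboron aldolate 11 (not isolated)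
Conditions: Bu2BOTf (1.2 equiv), Et3N (1.4 equiv), CH2Cl2, −78 °C to 0 °C, 1 h; 9 (1.1 equiv), −78 °C, 1 h, then 0 °C, 1 h; aq. KH2PO4/K2HPO4 buffer (pH 7), MeOH, 30 % H2O2, 0 °C
Reagents that add atoms: dibutylboron triflate, CCCCB(CCCC)OS(=O)(=O)C(F)(F)F (its Bu2B group stands only in 10 and 11)
Why: Evans boron syn glycolate aldol: soft enolisation gives only the Z enolate 10, which adds through a closed Zimmerman–Traxler chair on the face away from the benzyl group, setting C8 and C7 together as the (2S,3R) syn pair (typically above 20:1) that becomes (7R,8R) once C9 is a methyl group.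

Step 6
Reactants: 12 syn aldol adduct
Product: 13 (S)‑4‑benzyl‑3‑[(2S,3R)‑2‑(4‑allyl‑2‑methoxyphenoxy)‑3‑(tert‑butyldimethylsilyloxy)‑3‑(3,4,5‑trimethoxyphenyl)propanoyl]oxazolidin‑2‑one
Conditions: TBSOTf (1.3 equiv), 2,6‑lutidine (2 equiv), CH2Cl2, 0 °C, 1 h
Reagents that add atoms: tert‑butyldimethylsilyl triflate, CC(C)(C)[Si](C)(C)OS(=O)(=O)C(F)(F)F
Why: Silyl ether formation with the very electrophilic silyl triflate and a non‑nucleophilic base protects the hindered benzylic alcohol without retro‑aldol or epimerisation, and it blocks later oxetane formation and sulfonylation at C7–O.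

Step 7
Reactants: 13 TBS‑protected aldol adduct
Product: 14 (2R,3R)‑2‑(4‑allyl‑2‑methoxyphenoxy)‑3‑(tert‑butyldimethylsilyloxy)‑3‑(3,4,5‑trimethoxyphenyl)propan‑1‑ol
Conditions: LiBH4 (2 equiv), MeOH (2 equiv), THF, 0 °C, 2 h; sat. aq. NH4Cl
Reagents that add atoms: none
Why: Reductive cleavage of the imide (hydride addition to the more electrophilic exocyclic carbonyl, collapse to the aldehyde, second reduction) gives the primary alcohol without enolisation at C8 and returns the auxiliary; the C8 descriptor changes from S to R only through CIP priorities.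

Step 8
Reactants: 14 primary alcohol
Product: 15 (2R,3R)‑2‑(4‑allyl‑2‑methoxyphenoxy)‑3‑(tert‑butyldimethylsilyloxy)‑3‑(3,4,5‑trimethoxyphenyl)propyl 4‑methylbenzenesulfonate
Conditions: TsCl (1.5 equiv), Et3N (3 equiv), DMAP (0.1 equiv), CH2Cl2, 0 °C to rt, 6 h
Reagents that add atoms: 4‑toluenesulfonyl chloride, Cc1ccc(cc1)S(=O)(=O)Cl
Why: Sulfonate ester formation under DMAP nucleophilic catalysis turns the only free hydroxyl group into a good leaving group, and no bond to a stereocentre is broken.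

Step 9
Reactants: 15 primary tosylate
Product: 16 tert‑butyl{[(1R,2R)‑2‑(4‑allyl‑2‑methoxyphenoxy)‑1‑(3,4,5‑trimethoxyphenyl)propyl]oxy}dimethylsilane
Conditions: LiEt3BH (3 equiv, 1 M in THF), THF, 0 °C to rt, 4 h; sat. aq. NH4Cl
Reagents that add atoms: none
Why: SN2 hydride displacement of a primary tosylate by the very nucleophilic, weakly basic triethylborohydride gives the C9 methyl group, with C8 only adjacent to the reacting carbon and the alkene, silyl ether and aryl ethers inert.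

Step 10
Reactants: 16 allyl arene
Product: 18 3‑{4‑[(1R,2R)‑1‑(tert‑butyldimethylsilyloxy)‑1‑(3,4,5‑trimethoxyphenyl)propan‑2‑yloxy]‑3‑methoxyphenyl}propan‑1‑ol, via B‑alkyl‑9‑BBN adduct 17 (not isolated)
Conditions: 9‑BBN (1.5 equiv, 0.5 M in THF), 0 °C to rt, 4 h; then 3 M NaOH, 30 % H2O2, 0 °C to rt, 1 h
Reagents that add atoms: hydrogen peroxide, OO (gives the new O); 9‑borabicyclo[3.3.1]nonane, B1C2CCCC1CCC2 (its boron and ring stand only in 17)
Why: Brown hydroboration–oxidation: the bulky 9‑BBN puts boron on the terminal carbon of the monosubstituted alkene (above 99:1), and alkaline peroxide replaces C–B by C–O to give the primary alcohol while the TBS ether survives.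

Step 11
Reactants: 18 TBS‑protected surinamensinol A
Product: 19 surinamensinol A, (1R,2R)‑2‑[4‑(3‑hydroxypropyl)‑2‑methoxyphenoxy]‑1‑(3,4,5‑trimethoxyphenyl)propan‑1‑ol
Conditions: Bu4NF (1.5 equiv, 1 M in THF), THF, 0 °C to rt, 3 h; H2O
Reagents that add atoms: none
Why: Fluoride‑driven desilylation (strong Si–F bond) runs under non‑acidic conditions, so the electron‑rich benzylic C7 centre cannot ionise and the (7R,8R) configuration is kept.

## Compound list
1 | eugenol | C=CCc1ccc(O)c(OC)c1 | starting material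
2 | ethyl bromoacetate | CCOC(=O)CBr | starting material
3 | ethyl 2‑(4‑allyl‑2‑methoxyphenoxy)acetate | CCOC(=O)COc1ccc(CC=C)cc1OC | intermediate
4 | 2‑(4‑allyl‑2‑methoxyphenoxy)acetic acid | OC(=O)COc1ccc(CC=C)cc1OC | intermediate
5 | 2‑(4‑allyl‑2‑methoxyphenoxy)acetyl chloride | ClC(=O)COc1ccc(CC=C)cc1OC | intermediate
6 | (S)‑4‑benzyloxazolidin‑2‑one | O=C1N[C@@H](Cc2ccccc2)CO1 | starting material
7 | N‑lithio (S)‑4‑benzyloxazolidin‑2‑one | [Li]N1C(=O)OC[C@@H]1Cc1ccccc1 | intermediate (not isolated)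
8 | (S)‑3‑[2‑(4‑allyl‑2‑methoxyphenoxy)acetyl]‑4‑benzyloxazolidin‑2‑one | COc1cc(CC=C)ccc1OCC(=O)N1C(=O)OC[C@@H]1Cc1ccccc1 | intermediate
9 | 3,4,5‑trimethoxybenzaldehyde | COc1cc(C=O)cc(OC)c1OC | starting material
10 | Z‑dibutylboron enolate of 8 | CCCCB(CCCC)O/C(=C\Oc1ccc(CC=C)cc1OC)N1C(=O)OC[C@@H]1Cc1ccccc1 | intermediate (not isolated)
11 | dibutylboron aldolate (2S,3R) | COc1cc(CC=C)ccc1O[C@H](C(=O)N1C(=O)OC[C@@H]1Cc1ccccc1)[C@H](OB(CCCC)CCCC)c1cc(OC)c(OC)c(OC)c1 | intermediate (not isolated)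
12 | syn aldol adduct (2S,3R), (S)‑auxiliary | COc1cc(CC=C)ccc1O[C@H](C(=O)N1C(=O)OC[C@@H]1Cc1ccccc1)[C@H](O)c1cc(OC)c(OC)c(OC)c1 | intermediate
13 | TBS ether of 12 (2S,3R) | COc1cc(CC=C)ccc1O[C@H](C(=O)N1C(=O)OC[C@@H]1Cc1ccccc1)[C@H](O[Si](C)(C)C(C)(C)C)c1cc(OC)c(OC)c(OC)c1 | intermediate
14 | (2R,3R)‑2‑(4‑allyl‑2‑methoxyphenoxy)‑3‑(TBSO)‑3‑(3,4,5‑trimethoxyphenyl)propan‑1‑ol | COc1cc(CC=C)ccc1O[C@H](CO)[C@H](O[Si](C)(C)C(C)(C)C)c1cc(OC)c(OC)c(OC)c1 | intermediate
15 | tosylate of 14 (2R,3R) | COc1cc(CC=C)ccc1O[C@H](COS(=O)(=O)c2ccc(C)cc2)[C@H](O[Si](C)(C)C(C)(C)C)c3cc(OC)c(OC)c(OC)c3 | intermediate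
16 | tert‑butyl{[(1R,2R)‑2‑(4‑allyl‑2‑methoxyphenoxy)‑1‑(3,4,5‑trimethoxyphenyl)propyl]oxy}dimethylsilane | COc1cc(CC=C)ccc1O[C@H](C)[C@H](O[Si](C)(C)C(C)(C)C)c1cc(OC)c(OC)c(OC)c1 | intermediate
17 | B‑alkyl‑9‑BBN adduct of 16 | COc1cc(CCCB2C3CCCC2CCC3)ccc1O[C@H](C)[C@H](O[Si](C)(C)C(C)(C)C)c1cc(OC)c(OC)c(OC)c1 | intermediate (not isolated)
18 | 7‑O‑TBS surinamensinol A (1R,2R) | COc1cc(CCCO)ccc1O[C@H](C)[C@H](O[Si](C)(C)C(C)(C)C)c1cc(OC)c(OC)c(OC)c1 | intermediate
19 | surinamensinol A (7R,8R) | COc1cc(CCCO)ccc1O[C@H](C)[C@H](O)c1cc(OC)c(OC)c(OC)c1 | target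

## Step count and risk analysis
Total step count: 11. Longest linear sequence: 11 steps (1 → 19). Compounds 2, 6 and 9 are bought.

**Step 5.** The risks are slow addition to the electron‑rich aldehyde, retro‑aldol on work‑up, and eroded diastereoselectivity. The fallback sets out from 3 and comes back at 14. It makes the C7–C8 bond by a crossed Claisen condensation and sets both stereocentres afterwards by reduction.
- Ester 3 is deprotonated with LiN(SiMe3)2 (2.2 equiv, THF, −78 °C) to the chelated lithium enolate F1.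
- The enolate is acylated with commercial 3,4,5‑trimethoxybenzoyl chloride to the racemic, configurationally labile ethyl 2‑(4‑allyl‑2‑methoxyphenoxy)‑3‑oxo‑3‑(3,4,5‑trimethoxyphenyl)propanoate F2.
- Asymmetric transfer hydrogenation with dynamic kinetic resolution, using RuCl(p‑cymene)[(S,S)‑TsDPEN] (1 mol %) in HCO2H/Et3N 5:2 at 30 °C, leaves the isolated alkene alone. It gives the syn ester ethyl (2S,3R)‑2‑(4‑allyl‑2‑methoxyphenoxy)‑3‑hydroxy‑3‑(3,4,5‑trimethoxyphenyl)propanoate F3.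
- TBSOTf/2,6‑lutidine gives its silyl ether F4, and i‑Bu2AlH (2.5 equiv, CH2Cl2, −78 to 0 °C) reduces the ester to 14.

**Step 7.** The risk is endocyclic opening of the oxazolidinone, because the acyl group is crowded by the silyl ether. The fallback sets out from 12 and comes back at 15. It removes the auxiliary before any protection.
- NaBH4 (4 equiv) in THF/H2O 4:1 at 0 °C to rt reduces the unhindered hydroxy imide to (1R,2R)‑2‑(4‑allyl‑2‑methoxyphenoxy)‑1‑(3,4,5‑trimethoxyphenyl)propane‑1,3‑diol F5.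
- TsCl (1.1 equiv) with Et3N and catalytic Bu2SnO in CH2Cl2 sulfonylates only the primary hydroxyl group. This gives (2R,3R)‑2‑(4‑allyl‑2‑methoxyphenoxy)‑3‑hydroxy‑3‑(3,4,5‑trimethoxyphenyl)propyl 4‑methylbenzenesulfonate F6.
- TBSOTf/2,6‑lutidine at −78 to 0 °C then gives 15.

**Step 9.** The risks are slow SN2 next to the oxygenated, branched C8, attack at sulfur that returns 14, and elimination. The fallback sets out from 15 and comes back at 18. It replaces hydride SN2 by catalytic hydrogenolysis of an iodide, so the alkene is used up first.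
- 9‑BBN in THF gives the B‑alkyl‑9‑BBN adduct F7, and mild oxidation with NaBO3·4H2O in THF/H2O gives the hydroxypropyl tosylate F8.
- NaI (5 equiv) in refluxing acetone gives, by Finkelstein exchange, 3‑{4‑[(1R,2S)‑1‑(tert‑butyldimethylsilyloxy)‑3‑iodo‑1‑(3,4,5‑trimethoxyphenyl)propan‑2‑yloxy]‑3‑methoxyphenyl}propan‑1‑ol F9. The geometry is unchanged, and the C8 descriptor changes only through CIP priority.
- H2 (1 atm), Pd/C and Et3N (2 equiv) in EtOAc/MeOH cleave the C–I bond to give 18. The amine suppresses benzylic C–O hydrogenolysis.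

## Further compounds
F1 | step 5 | lithium enolate of 3 (OLi cis to OAr) | [Li]O/C(OCC)=C\Oc1ccc(CC=C)cc1OC
F2 | step 5 | ethyl 2‑(4‑allyl‑2‑methoxyphenoxy)‑3‑oxo‑3‑(3,4,5‑trimethoxyphenyl)propanoate (racemic) | CCOC(=O)C(Oc1ccc(CC=C)cc1OC)C(=O)c1cc(OC)c(OC)c(OC)c1
F3 | step 5 | ethyl (2S,3R)‑2‑(4‑allyl‑2‑methoxyphenoxy)‑3‑hydroxy‑3‑(3,4,5‑trimethoxyphenyl)propanoate | COc1cc(CC=C)ccc1O[C@H](C(=O)OCC)[C@H](O)c1cc(OC)c(OC)c(OC)c1
F4 | step 5 | ethyl (2S,3R)‑2‑(4‑allyl‑2‑methoxyphenoxy)‑3‑(tert‑butyldimethylsilyloxy)‑3‑(3,4,5‑trimethoxyphenyl)propanoate | COc1cc(CC=C)ccc1O[C@H](C(=O)OCC)[C@H](O[Si](C)(C)C(C)(C)C)c1cc(OC)c(OC)c(OC)c1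
F5 | step 7 | (1R,2R)‑2‑(4‑allyl‑2‑methoxyphenoxy)‑1‑(3,4,5‑trimethoxyphenyl)propane‑1,3‑diol | COc1cc(CC=C)ccc1O[C@H](CO)[C@H](O)c1cc(OC)c(OC)c(OC)c1
F6 | step 7 | (2R,3R)‑2‑(4‑allyl‑2‑methoxyphenoxy)‑3‑hydroxy‑3‑(3,4,5‑trimethoxyphenyl)propyl 4‑methylbenzenesulfonate | COc1cc(CC=C)ccc1O[C@H](COS(=O)(=O)c2ccc(C)cc2)[C@H](O)c3cc(OC)c(OC)c(OC)c3
F7 | step 9 | B‑alkyl‑9‑BBN adduct of 15 | COc1cc(CCCB2C3CCCC2CCC3)ccc1O[C@H](COS(=O)(=O)c2ccc(C)cc2)[C@H](O[Si](C)(C)C(C)(C)C)c3cc(OC)c(OC)c(OC)c3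
F8 | step 9 | (2R,3R)‑3‑(tert‑butyldimethylsilyloxy)‑2‑[4‑(3‑hydroxypropyl)‑2‑methoxyphenoxy]‑3‑(3,4,5‑trimethoxyphenyl)propyl 4‑methylbenzenesulfonate | COc1cc(CCCO)ccc1O[C@H](COS(=O)(=O)c2ccc(C)cc2)[C@H](O[Si](C)(C)C(C)(C)C)c3cc(OC)c(OC)c(OC)c3
F9 | step 9 | 3‑{4‑[(1R,2S)‑1‑(tert‑butyldimethylsilyloxy)‑3‑iodo‑1‑(3,4,5‑trimethoxyphenyl)propan‑2‑yloxy]‑3‑methoxyphenyl}propan‑1‑ol | COc1cc(CCCO)ccc1O[C@H](CI)[C@H](O[Si](C)(C)C(C)(C)C)c1cc(OC)c(OC)c(OC)c1
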